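**Plan**

- Retrosynthesis: the C8 ester is cut first. Then C3–C2, C2–O1 and C8a–C3a are cut together (hetero-Pauson–Khand retron), which opens both lactone and cycloheptane to an acyclic allenyl aldehyde. That chain is cut at C4–C5 (propargylation, then one-carbon homologation to the allene), at C15–C16 (propenyl ketone from an acid) and at C6–C7 (Ireland–Claisen), back to L-threitol acetonide and (E)-crotyl alcohol.
- Enabling feature: the α-methylene lactone O1–C2(=O)–C3(=CH2) sits on the C8a–C3a bond, which is also a bond of the seven-membered ring C3a–C4–C5–C6–C7–C8–C8a. C8a–O1 is therefore an aldehyde C=O, C3a–C3(=CH2) an allene C=C and C2 one CO, so a single [2+2+1] event closes both rings.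
- Forward order: the chain is built on a dioxolane (temporary ring over O7/O8, the turn element). Step 12 closes cycloheptane and lactone together. Then the acetonide is removed, the C8 ester is put on, and the C5 carbinol (oxidation-level helper that avoids an enolisable β-allenyl ketone) is oxidised last.
- Stereochemistry: C8 from L-threitol; C7 and C6 from the Ireland–Claisen step (attack anti to the C8a arm on the dioxolane, chair transition state with the E-crotyl unit); C5 (temporary) by chelation control; C8a and C3a in the key step; the ester centre from (R)-2-methylbutanoic acid.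
- Numbering: atom numbers are those of the target core (O1, C2, C3, C3a, C4–C8, C8a; C15 = side-chain carbonyl) and are kept for all intermediates.

Key step: step 12

Remark: (+)-2,3-O-isopropylidene-L-threitol, (E)-crotyl alcohol, (E)-1-bromoprop-1-ene and (R)-2-methylbutanoic acid are taken as purchasable; catalyst-bound ruthenium and palladium species are mechanistic states and carry no compound number.

**Route**

Step 1
Reactants: 1 (4S,5S)-2,2-dimethyl-1,3-dioxolane-4,5-dimethanol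
Product: 2 [(4S,5S)-5-{[(4-methoxybenzyl)oxy]methyl}-2,2-dimethyl-1,3-dioxolan-4-yl]methanol
Conditions: NaH (1 equiv), 4-methoxybenzyl chloride (1 equiv), Bu4NI (cat.), THF, 0 °C to 23 °C
Reagents that add atoms: 4-methoxybenzyl chloride, COc1ccc(CCl)cc1
Why: Williamson mono-etherification of a C2-symmetric diol, whose two hydroxyls are homotopic, should give a single mono-ether with both stereocentres untouched.

Step 2
Reactants: 2 [(4S,5S)-5-{[(4-methoxybenzyl)oxy]methyl}-2,2-dimethyl-1,3-dioxolan-4-yl]methanol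
Product: 3 (4R,5S)-5-{[(4-methoxybenzyl)oxy]methyl}-2,2-dimethyl-1,3-dioxolane-4-carboxylic acid
Conditions: TEMPO (cat.), PhI(OAc)2, MeCN/H2O (1:1), 23 °C
Reagents that add atoms: water, O
Why: Oxoammonium-mediated oxidation of the primary alcohol through the aldehyde hydrate should give the acid without touching the benzylic ether or the acetonide; the α-centre is destroyed on purpose in step 4, so its integrity is not critical.

Step 3
Reactants: 3 (4R,5S)-5-{[(4-methoxybenzyl)oxy]methyl}-2,2-dimethyl-1,3-dioxolane-4-carboxylic acid; 4 (2E)-but-2-en-1-ol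
Product: 5 (2E)-but-2-en-1-yl (4R,5S)-5-{[(4-methoxybenzyl)oxy]methyl}-2,2-dimethyl-1,3-dioxolane-4-carboxylate
Conditions: DCC, DMAP (cat.), CH2Cl2, 0 °C to 23 °C
Reagents that add atoms: none
Why: Steglich esterification of an unhindered primary allylic alcohol should proceed cleanly and keeps the E geometry of the crotyl unit.

Step 4
Reactants: 5 (2E)-but-2-en-1-yl (4R,5S)-5-{[(4-methoxybenzyl)oxy]methyl}-2,2-dimethyl-1,3-dioxolane-4-carboxylate
Product: 8 (4S,5S)-4-[(2S)-but-3-en-2-yl]-5-{[(4-methoxybenzyl)oxy]methyl}-2,2-dimethyl-1,3-dioxolane-4-carboxylic acid, via silyl ketene acetal 6 (not isolated), via trimethylsilyl ester 7 (not isolated)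
Conditions: LiN(SiMe3)2, Me3SiCl, THF, −78 °C to 23 °C; then dilute aqueous HCl, 0 °C
Reagents that add atoms: none
Why: Ireland–Claisen rearrangement of an α-alkoxy ester: the β-oxygen is held in the dioxolane out of alignment for elimination, the ketene acetal should form with OSiMe3 syn to the ring oxygen O7, the allyl terminus should add to the face anti to the CH2O(4-methoxybenzyl) arm on C8 (sets C7), and a chair transition state with the E-crotyl methyl equatorial should set C6 (O7/methyl syn).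

Step 5
Reactants: 8 (4S,5S)-4-[(2S)-but-3-en-2-yl]-5-{[(4-methoxybenzyl)oxy]methyl}-2,2-dimethyl-1,3-dioxolane-4-carboxylic acid
Product: 9 (2E)-1-[(4S,5S)-4-[(2S)-but-3-en-2-yl]-5-{[(4-methoxybenzyl)oxy]methyl}-2,2-dimethyl-1,3-dioxolan-4-yl]but-2-en-1-one
Conditions: (E)-1-bromoprop-1-ene, t-BuLi (2 equiv per bromide), Et2O, −78 °C; then 8 (one third equiv), THF, −78 °C to 0 °C; poured into cold H2O
Reagents that add atoms: (E)-prop-1-enyllithium, C/C=C/[Li] (made in the flask from (E)-1-bromoprop-1-ene, C/C=C/Br)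
Why: Addition of an alkenyllithium to the lithium carboxylate gives a dilithium gem-diolate that cannot add a second time and collapses to the ketone on quench; the acid has no α-hydrogen, and halogen–lithium exchange keeps the E geometry.

Step 6
Reactants: 9 (2E)-1-[(4S,5S)-4-[(2S)-but-3-en-2-yl]-5-{[(4-methoxybenzyl)oxy]methyl}-2,2-dimethyl-1,3-dioxolan-4-yl]but-2-en-1-one
Product: 11 (2R)-2-[(4S,5S)-4-[(2E)-but-2-enoyl]-5-{[(4-methoxybenzyl)oxy]methyl}-2,2-dimethyl-1,3-dioxolan-4-yl]propanal, via vicinal diol 10 (not isolated)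
Conditions: OsO4 (2 mol %), NaIO4, 2,6-lutidine, 1,4-dioxane/H2O (3:1), 23 °C
Reagents that add atoms: osmium tetroxide, O=[Os](=O)(=O)=O (oxygen donor, restored by sodium periodate, [Na+].[O-]I(=O)(=O)=O)
Why: Lemieux–Johnson cleavage should select the electron-rich monosubstituted vinyl group over the electron-poor conjugated enone alkene, and the lutidine buffer should keep the α-methyl aldehyde from epimerising.

Step 7
Reactants: 11 (2R)-2-[(4S,5S)-4-[(2E)-but-2-enoyl]-5-{[(4-methoxybenzyl)oxy]methyl}-2,2-dimethyl-1,3-dioxolan-4-yl]propanal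
Product: 12 (2E)-1-[(4S,5S)-4-[(2S,3S)-3-hydroxyhex-5-yn-2-yl]-5-{[(4-methoxybenzyl)oxy]methyl}-2,2-dimethyl-1,3-dioxolan-4-yl]but-2-en-1-one
Conditions: allenyltributylstannane, MgBr2·OEt2, CH2Cl2, −20 °C
Reagents that add atoms: allenyltributylstannane, C=C=C[Sn](CCCC)(CCCC)CCCC
Why: Chelation-controlled SE2' propargylation: magnesium should bridge the aldehyde oxygen and the β-oxygen O7 in a six-membered Cram chelate, and the stannane should attack anti to the C6 methyl to give the 5,6-anti (5S) carbinol, with the aldehyde reacting in preference to the hindered enone.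

Step 8
Reactants: 12 (2E)-1-[(4S,5S)-4-[(2S,3S)-3-hydroxyhex-5-yn-2-yl]-5-{[(4-methoxybenzyl)oxy]methyl}-2,2-dimethyl-1,3-dioxolan-4-yl]but-2-en-1-one
Product: 13 (2E)-1-[(4S,5S)-4-[(2S,3S)-3-{[tert-butyl(dimethyl)silyl]oxy}hex-5-yn-2-yl]-5-{[(4-methoxybenzyl)oxy]methyl}-2,2-dimethyl-1,3-dioxolan-4-yl]but-2-en-1-one
Conditions: t-BuMe2SiOTf, 2,6-lutidine, CH2Cl2, −78 °C to 0 °C
Reagents that add atoms: tert-butyldimethylsilyl trifluoromethanesulfonate, CC(C)(C)[Si](C)(C)OS(=O)(=O)C(F)(F)F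
Why: Silyl triflate silylation of a hindered secondary alcohol is standard and should trap the open hydroxy ketone form (the conjugated ketone disfavours the cyclic hemiketal).

Step 9
Reactants: 13 (2E)-1-[(4S,5S)-4-[(2S,3S)-3-{[tert-butyl(dimethyl)silyl]oxy}hex-5-yn-2-yl]-5-{[(4-methoxybenzyl)oxy]methyl}-2,2-dimethyl-1,3-dioxolan-4-yl]but-2-en-1-one
Product: 15 (2E)-1-[(4S,5S)-4-[(2S,3S)-3-{[tert-butyl(dimethyl)silyl]oxy}hepta-5,6-dien-2-yl]-5-{[(4-methoxybenzyl)oxy]methyl}-2,2-dimethyl-1,3-dioxolan-4-yl]but-2-en-1-one, via propargylic amine 14 (not isolated)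
Conditions: paraformaldehyde, CuI (0.5 equiv), dicyclohexylamine, 1,4-dioxane, reflux
Reagents that add atoms: formaldehyde (as paraformaldehyde), C=O
Why: Crabbé homologation: copper-mediated Mannich coupling gives the propargylic amine, which transfers hydride from an N–CH to the alkyne and expels the imine to leave the terminal allene; the bulky secondary amine should not add to the β-methyl enone and no stereocentre is involved.

Step 10
Reactants: 15 (2E)-1-[(4S,5S)-4-[(2S,3S)-3-{[tert-butyl(dimethyl)silyl]oxy}hepta-5,6-dien-2-yl]-5-{[(4-methoxybenzyl)oxy]methyl}-2,2-dimethyl-1,3-dioxolan-4-yl]but-2-en-1-one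
Product: 16 (2E)-1-[(4S,5S)-4-[(2S,3S)-3-{[tert-butyl(dimethyl)silyl]oxy}hepta-5,6-dien-2-yl]-5-(hydroxymethyl)-2,2-dimethyl-1,3-dioxolan-4-yl]but-2-en-1-one
Conditions: DDQ, CH2Cl2/pH 7 buffer (10:1), 0 °C
Reagents that add atoms: none
Why: Oxidative cleavage of the electron-rich 4-methoxybenzyl ether by DDQ is orthogonal to the silyl ether, acetonide, allene and enone.

Step 11
Reactants: 16 (2E)-1-[(4S,5S)-4-[(2S,3S)-3-{[tert-butyl(dimethyl)silyl]oxy}hepta-5,6-dien-2-yl]-5-(hydroxymethyl)-2,2-dimethyl-1,3-dioxolan-4-yl]but-2-en-1-one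
Product: 17 (4R,5S)-5-[(2E)-but-2-enoyl]-5-[(2S,3S)-3-{[tert-butyl(dimethyl)silyl]oxy}hepta-5,6-dien-2-yl]-2,2-dimethyl-1,3-dioxolane-4-carbaldehyde
Conditions: Dess–Martin periodinane, pyridine, CH2Cl2, 0 °C to 23 °C
Reagents that add atoms: none
Why: Dess–Martin oxidation under buffered, non-basic conditions should give the α-alkoxy aldehyde without epimerisation at C8; any hemiketal with the C15 ketone drains through the open form.

Step 12
Reactants: 17 (4R,5S)-5-[(2E)-but-2-enoyl]-5-[(2S,3S)-3-{[tert-butyl(dimethyl)silyl]oxy}hepta-5,6-dien-2-yl]-2,2-dimethyl-1,3-dioxolane-4-carbaldehyde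
Product: 18 (3aR,5S,6S,7S,8S,8aR)-7-[(2E)-but-2-enoyl]-5-{[tert-butyl(dimethyl)silyl]oxy}-7,8-(isopropylidenedioxy)-6-methyl-3-methylideneoctahydro-2H-cyclohepta[b]furan-2-one
Conditions: Ru3(CO)12 (5 mol %), CO (10 atm), 1,4-dioxane (0.005 M), 120 °C
Reagents that add atoms: carbon monoxide, [C-]#[O+]
Why: Proposed new method: a zerovalent ruthenium carbonyl fragment binds the C8a aldehyde and the internal C3a=C3 bond of the allene and couples them oxidatively (C8a–C3a bond, seven-membered ring) to an oxaruthenacyclopentane, CO inserts into the Ru–C3 alkenyl bond (the C3–C2 bond), and C2–O1 reductive elimination releases the lactone and the catalyst. The closest known reaction type is the Ru3(CO)12-catalysed (or Mo(CO)6-mediated) hetero-Pauson–Khand cyclocarbonylation of allenyl aldehydes to cis-fused α-methylene-γ-butyrolactones on five- and six-membered rings; the five-atom tether and the trans ring fusion are the extension. The cycloheptane closes in 7-exo fashion at the proximal allene carbon (C3 and its CH2 stay outside the ring) and the γ-lactone closes as the [2+2+1] union of C8a=O, C3a=C3 and CO. C8a and C3a are set together in the oxidative coupling through a chair-like seven-membered transition state in which the trans-dioxolane holds O7 and O8 equatorial (crotonoyl axial), the 5S silyloxy group is equatorial and the forming Ru–O and Ru–C3 bonds are equatorial, which puts H8a and H3a trans and O1 trans to O8; a five-atom tether, unlike the three- and four-atom tethers of the known cases, can take up a trans-fused metallacycle without strain. The step needs the aldehyde to react in preference to the C15 enone carbonyl (which could close a six-membered ring) and the internal in preference to the terminal allene bond; the first is secured by the conjugated, neopentyl-type ketone on the fully substituted C7, the second by ring size (the alternative is eight-membered). The acetonide turn between C6 and C8a and high dilution are there to favour ring closure over oligomerisation.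

Step 13
Reactants: 18 (3aR,5S,6S,7S,8S,8aR)-7-[(2E)-but-2-enoyl]-5-{[tert-butyl(dimethyl)silyl]oxy}-7,8-(isopropylidenedioxy)-6-methyl-3-methylideneoctahydro-2H-cyclohepta[b]furan-2-one
Product: 19 (3aR,5S,6S,7S,8S,8aR)-7-[(2E)-but-2-enoyl]-5-{[tert-butyl(dimethyl)silyl]oxy}-7,8-dihydroxy-6-methyl-3-methylideneoctahydro-2H-cyclohepta[b]furan-2-one
Conditions: AcOH/H2O (4:1), 40 °C
Reagents that add atoms: none
Why: Acid hydrolysis of the acetal should be fast because the dioxolane is trans-fused to the seven-membered ring and strained, and faster than cleavage of the secondary silyl ether, while lactone, enone and exocyclic alkene are acid-stable.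

Step 14
Reactants: 19 (3aR,5S,6S,7S,8S,8aR)-7-[(2E)-but-2-enoyl]-5-{[tert-butyl(dimethyl)silyl]oxy}-7,8-dihydroxy-6-methyl-3-methylideneoctahydro-2H-cyclohepta[b]furan-2-one; 20 (2R)-2-methylbutanoic acid
Product: 21 (3aR,5S,6S,7S,8S,8aR)-7-[(2E)-but-2-enoyl]-5-{[tert-butyl(dimethyl)silyl]oxy}-7-hydroxy-6-methyl-3-methylidene-2-oxooctahydro-2H-cyclohepta[b]furan-8-yl (2R)-2-methylbutanoate
Conditions: DCC, DMAP (cat.), CH2Cl2, 0 °C to 23 °C
Reagents that add atoms: none
Why: Steglich esterification should acylate only the equatorial secondary C8 hydroxyl (the tertiary C7 hydroxyl is inert), and the α-centre of the acid is not expected to epimerise at low temperature.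

Step 15
Reactants: 21 (3aR,5S,6S,7S,8S,8aR)-7-[(2E)-but-2-enoyl]-5-{[tert-butyl(dimethyl)silyl]oxy}-7-hydroxy-6-methyl-3-methylidene-2-oxooctahydro-2H-cyclohepta[b]furan-8-yl (2R)-2-methylbutanoate
Product: 22 (3aR,5S,6S,7S,8S,8aR)-7-[(2E)-but-2-enoyl]-5,7-dihydroxy-6-methyl-3-methylidene-2-oxooctahydro-2H-cyclohepta[b]furan-8-yl (2R)-2-methylbutanoate
Conditions: HF·pyridine, pyridine, THF, 0 °C to 23 °C
Reagents that add atoms: none
Why: Buffered fluoride desilylation is non-nucleophilic toward the α-methylene lactone and the ester; the freed C5 hydroxyl is trans to the crotonoyl group and cannot form a hemiketal with it.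

Step 16
Reactants: 22 (3aR,5S,6S,7S,8S,8aR)-7-[(2E)-but-2-enoyl]-5,7-dihydroxy-6-methyl-3-methylidene-2-oxooctahydro-2H-cyclohepta[b]furan-8-yl (2R)-2-methylbutanoate
Product: 23 (3aR,6R,7S,8S,8aR)-7-[(2E)-but-2-enoyl]-7-hydroxy-6-methyl-3-methylidene-2,5-dioxooctahydro-2H-cyclohepta[b]furan-8-yl (2R)-2-methylbutanoate
Conditions: Dess–Martin periodinane, pyridine, CH2Cl2, 0 °C
Reagents that add atoms: none
Why: Dess–Martin oxidation should convert the only secondary carbinol to the C5 ketone under neutral conditions, so the base-sensitive tertiary aldol and the epimerisable C6 are formed in the final, mildest step.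

**Compound list**

1 | (4S,5S)-2,2-dimethyl-1,3-dioxolane-4,5-dimethanol [(+)-2,3-O-isopropylidene-L-threitol] | OC[C@@H]1OC(C)(C)O[C@H]1CO | starting material
2 | [(4S,5S)-5-{[(4-methoxybenzyl)oxy]methyl}-2,2-dimethyl-1,3-dioxolan-4-yl]methanol | OC[C@@H]1OC(C)(C)O[C@H]1COCc1ccc(OC)cc1 | intermediate
3 | (4R,5S)-5-{[(4-methoxybenzyl)oxy]methyl}-2,2-dimethyl-1,3-dioxolane-4-carboxylic acid | OC(=O)[C@@H]1OC(C)(C)O[C@H]1COCc1ccc(OC)cc1 | intermediate
4 | (2E)-but-2-en-1-ol | C/C=C/CO | starting material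
5 | (2E)-but-2-en-1-yl (4R,5S)-5-{[(4-methoxybenzyl)oxy]methyl}-2,2-dimethyl-1,3-dioxolane-4-carboxylate | C/C=C/COC(=O)[C@@H]1OC(C)(C)O[C@H]1COCc1ccc(OC)cc1 | intermediate
6 | O-crotyl O-trimethylsilyl ketene acetal of 5 (OSiMe3 syn to ring oxygen O7; C8 unchanged) | C/C=C/CO/C(O[Si](C)(C)C)=C1/OC(C)(C)O[C@H]1COCc1ccc(OC)cc1 | intermediate
7 | trimethylsilyl (4S,5S)-4-[(2S)-but-3-en-2-yl]-5-{[(4-methoxybenzyl)oxy]methyl}-2,2-dimethyl-1,3-dioxolane-4-carboxylate | C[Si](C)(C)OC(=O)[C@@]1([C@@H](C)C=C)OC(C)(C)O[C@H]1COCc1ccc(OC)cc1 | intermediate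
8 | (4S,5S)-4-[(2S)-but-3-en-2-yl]-5-{[(4-methoxybenzyl)oxy]methyl}-2,2-dimethyl-1,3-dioxolane-4-carboxylic acid | OC(=O)[C@@]1([C@@H](C)C=C)OC(C)(C)O[C@H]1COCc1ccc(OC)cc1 | intermediate
9 | (2E)-1-[(4S,5S)-4-[(2S)-but-3-en-2-yl]-5-{[(4-methoxybenzyl)oxy]methyl}-2,2-dimethyl-1,3-dioxolan-4-yl]but-2-en-1-one | C/C=C/C(=O)[C@@]1([C@@H](C)C=C)OC(C)(C)O[C@H]1COCc1ccc(OC)cc1 | intermediate
10 | vicinal diol of 9 (3,4-dihydroxybutan-2-yl side chain, both carbinol epimers) | C/C=C/C(=O)[C@@]1([C@@H](C)C(O)CO)OC(C)(C)O[C@H]1COCc1ccc(OC)cc1 | intermediate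
11 | (2R)-2-[(4S,5S)-4-[(2E)-but-2-enoyl]-5-{[(4-methoxybenzyl)oxy]methyl}-2,2-dimethyl-1,3-dioxolan-4-yl]propanal | C/C=C/C(=O)[C@@]1([C@@H](C)C=O)OC(C)(C)O[C@H]1COCc1ccc(OC)cc1 | intermediate
12 | (2E)-1-[(4S,5S)-4-[(2S,3S)-3-hydroxyhex-5-yn-2-yl]-5-{[(4-methoxybenzyl)oxy]methyl}-2,2-dimethyl-1,3-dioxolan-4-yl]but-2-en-1-one | C/C=C/C(=O)[C@@]1([C@@H](C)[C@@H](O)CC#C)OC(C)(C)O[C@H]1COCc1ccc(OC)cc1 | intermediate
13 | (2E)-1-[(4S,5S)-4-[(2S,3S)-3-{[tert-butyl(dimethyl)silyl]oxy}hex-5-yn-2-yl]-5-{[(4-methoxybenzyl)oxy]methyl}-2,2-dimethyl-1,3-dioxolan-4-yl]but-2-en-1-one | C/C=C/C(=O)[C@@]1([C@@H](C)[C@@H](O[Si](C)(C)C(C)(C)C)CC#C)OC(C)(C)O[C@H]1COCc1ccc(OC)cc1 | intermediate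
14 | (2E)-1-[(4S,5S)-4-[(2S,3S)-3-{[tert-butyl(dimethyl)silyl]oxy}-7-(dicyclohexylamino)hept-5-yn-2-yl]-5-{[(4-methoxybenzyl)oxy]methyl}-2,2-dimethyl-1,3-dioxolan-4-yl]but-2-en-1-one | C/C=C/C(=O)[C@@]1([C@@H](C)[C@@H](O[Si](C)(C)C(C)(C)C)CC#CCN(C2CCCCC2)C2CCCCC2)OC(C)(C)O[C@H]1COCc1ccc(OC)cc1 | intermediate
15 | (2E)-1-[(4S,5S)-4-[(2S,3S)-3-{[tert-butyl(dimethyl)silyl]oxy}hepta-5,6-dien-2-yl]-5-{[(4-methoxybenzyl)oxy]methyl}-2,2-dimethyl-1,3-dioxolan-4-yl]but-2-en-1-one | C/C=C/C(=O)[C@@]1([C@@H](C)[C@@H](O[Si](C)(C)C(C)(C)C)CC=C=C)OC(C)(C)O[C@H]1COCc1ccc(OC)cc1 | intermediate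
16 | (2E)-1-[(4S,5S)-4-[(2S,3S)-3-{[tert-butyl(dimethyl)silyl]oxy}hepta-5,6-dien-2-yl]-5-(hydroxymethyl)-2,2-dimethyl-1,3-dioxolan-4-yl]but-2-en-1-one | C/C=C/C(=O)[C@@]1([C@@H](C)[C@@H](O[Si](C)(C)C(C)(C)C)CC=C=C)OC(C)(C)O[C@H]1CO | intermediate
17 | (4R,5S)-5-[(2E)-but-2-enoyl]-5-[(2S,3S)-3-{[tert-butyl(dimethyl)silyl]oxy}hepta-5,6-dien-2-yl]-2,2-dimethyl-1,3-dioxolane-4-carbaldehyde | C/C=C/C(=O)[C@@]1([C@@H](C)[C@@H](O[Si](C)(C)C(C)(C)C)CC=C=C)OC(C)(C)O[C@H]1C=O | intermediate
18 | (3aR,5S,6S,7S,8S,8aR)-7-[(2E)-but-2-enoyl]-5-{[tert-butyl(dimethyl)silyl]oxy}-7,8-(isopropylidenedioxy)-6-methyl-3-methylideneoctahydro-2H-cyclohepta[b]furan-2-one | C=C1C(=O)O[C@@H]2[C@@H]1C[C@H](O[Si](C)(C)C(C)(C)C)[C@H](C)[C@@](OC3(C)C)(C(=O)/C=C/C)[C@H]2O3 | intermediate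
19 | (3aR,5S,6S,7S,8S,8aR)-7-[(2E)-but-2-enoyl]-5-{[tert-butyl(dimethyl)silyl]oxy}-7,8-dihydroxy-6-methyl-3-methylideneoctahydro-2H-cyclohepta[b]furan-2-one | C=C1C(=O)O[C@@H]2[C@@H]1C[C@H](O[Si](C)(C)C(C)(C)C)[C@H](C)[C@@](O)(C(=O)/C=C/C)[C@H]2O | intermediate
20 | (2R)-2-methylbutanoic acid | CC[C@@H](C)C(=O)O | starting material
21 | (3aR,5S,6S,7S,8S,8aR)-7-[(2E)-but-2-enoyl]-5-{[tert-butyl(dimethyl)silyl]oxy}-7-hydroxy-6-methyl-3-methylidene-2-oxooctahydro-2H-cyclohepta[b]furan-8-yl (2R)-2-methylbutanoate | C=C1C(=O)O[C@@H]2[C@@H]1C[C@H](O[Si](C)(C)C(C)(C)C)[C@H](C)[C@@](O)(C(=O)/C=C/C)[C@H]2OC(=O)[C@H](C)CC | intermediate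
22 | (3aR,5S,6S,7S,8S,8aR)-7-[(2E)-but-2-enoyl]-5,7-dihydroxy-6-methyl-3-methylidene-2-oxooctahydro-2H-cyclohepta[b]furan-8-yl (2R)-2-methylbutanoate | C=C1C(=O)O[C@@H]2[C@@H]1C[C@H](O)[C@H](C)[C@@](O)(C(=O)/C=C/C)[C@H]2OC(=O)[C@H](C)CC | intermediate
23 | (3aR,6R,7S,8S,8aR)-7-[(2E)-but-2-enoyl]-7-hydroxy-6-methyl-3-methylidene-2,5-dioxooctahydro-2H-cyclohepta[b]furan-8-yl (2R)-2-methylbutanoate | C=C1C(=O)O[C@@H]2[C@@H]1CC(=O)[C@H](C)[C@@](O)(C(=O)/C=C/C)[C@H]2OC(=O)[C@H](C)CC | target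

**Count**

Total steps: 16. Longest linear sequence: 16 steps (from 1).

**Steps most likely to fail, with fallbacks**

Step 12 (proposed new method). What may go wrong: the oxidative coupling may fail to close the seven-membered ring (oligomerisation, decarbonylation of the aldehyde), may deliver the cis ring fusion or the C8a epimer, or may engage the enone carbonyl. The fallback uses known chemistry and closes the two rings one after the other. It sets out from 17. Bromine (1 equiv, CH2Cl2, −78 °C) should add across the terminal allene bond to give (4R,5S)-5-[(2E)-but-2-enoyl]-5-[(2S,3S,5E)-6,7-dibromo-3-{[tert-butyl(dimethyl)silyl]oxy}hept-5-en-2-yl]-2,2-dimethyl-1,3-dioxolane-4-carbaldehyde F1; its geometric and allylic isomers converge in the next step. CrCl2 in THF under high dilution should turn the allylic bromide into an allylchromium that adds through C3a to the aldehyde (intramolecular Nozaki–Hiyama allylation, anti addition, the alkenyl bromide untouched in the absence of nickel). This gives the trans-2-(1-bromovinyl)cycloheptanol F2, which carries the acetonide and silyl ether of 18. Alkoxycarbonylation of the alkenyl bromide by the C8a hydroxyl (Pd(PPh3)4 cat., CO 1 atm, Et3N, MeCN, 60 °C) then forms the C3–C2 bond, and the route is rejoined at 18.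

Step 4. What may go wrong: erosion of stereocontrol at C6 if the ketene acetal forms with the other geometry, or β-elimination of the ester enolate on warming. The fallback takes C6 from the chiral pool instead and sets out from 5. The lithium enolate (LDA, THF, −78 °C) is alkylated with ethyl (2R)-2-{[(trifluoromethyl)sulfonyl]oxy}propanoate (SN2 with inversion, attack again anti to the C8 arm) to give (2E)-but-2-en-1-yl (4S,5S)-4-[(2R)-1-ethoxy-1-oxopropan-2-yl]-5-{[(4-methoxybenzyl)oxy]methyl}-2,2-dimethyl-1,3-dioxolane-4-carboxylate F3. DIBAL-H (1 equiv, CH2Cl2, −78 °C) should reduce the less hindered ethyl ester to (2E)-but-2-en-1-yl (4S,5S)-5-{[(4-methoxybenzyl)oxy]methyl}-2,2-dimethyl-4-[(2R)-1-oxopropan-2-yl]-1,3-dioxolane-4-carboxylate F4. Wittig methylenation (Ph3P=CH2, THF, 0 °C) gives (2E)-but-2-en-1-yl (4S,5S)-4-[(2S)-but-3-en-2-yl]-5-{[(4-methoxybenzyl)oxy]methyl}-2,2-dimethyl-1,3-dioxolane-4-carboxylate F5. Removal of the crotyl ester (Pd(PPh3)4, morpholine, THF) comes back to the route at 8.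

Step 13. What may go wrong: loss of the C5 silyl ether alongside acetal hydrolysis, after which the two secondary hydroxyls could not be told apart in step 14. The fallback changes the order of the endgame so that no such selectivity is needed, and sets out from 18. HF·pyridine gives (3aR,5S,6S,7S,8S,8aR)-7-[(2E)-but-2-enoyl]-5-hydroxy-7,8-(isopropylidenedioxy)-6-methyl-3-methylideneoctahydro-2H-cyclohepta[b]furan-2-one F6. Dess–Martin oxidation gives (3aR,6R,7S,8S,8aR)-7-[(2E)-but-2-enoyl]-7,8-(isopropylidenedioxy)-6-methyl-3-methylidenehexahydro-2H-cyclohepta[b]furan-2,5(3H)-dione F7. Aqueous trifluoroacetic acid (CH2Cl2, 0 °C) removes the acetonide to give (3aR,6R,7S,8S,8aR)-7-[(2E)-but-2-enoyl]-7,8-dihydroxy-6-methyl-3-methylidenehexahydro-2H-cyclohepta[b]furan-2,5(3H)-dione F8. Its only secondary hydroxyl is esterified with 20 (DCC, DMAP cat., CH2Cl2, 0 °C), which comes back to the route at 23.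

**Further compounds**

F1 | step 12 | (4R,5S)-5-[(2E)-but-2-enoyl]-5-[(2S,3S,5E)-6,7-dibromo-3-{[tert-butyl(dimethyl)silyl]oxy}hept-5-en-2-yl]-2,2-dimethyl-1,3-dioxolane-4-carbaldehyde | C/C=C/C(=O)[C@@]1([C@@H](C)[C@@H](O[Si](C)(C)C(C)(C)C)C/C=C(Br)\CBr)OC(C)(C)O[C@H]1C=O
F2 | step 12 | trans-2-(1-bromovinyl)cycloheptanol corresponding to 18 (C8a–OH free, C3a bearing C(Br)=CH2, acetonide and silyl ether retained) | C=C(Br)[C@H]1C[C@H](O[Si](C)(C)C(C)(C)C)[C@H](C)[C@@](OC2(C)C)(C(=O)/C=C/C)[C@@H](O2)[C@@H]1O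
F3 | step 4 | (2E)-but-2-en-1-yl (4S,5S)-4-[(2R)-1-ethoxy-1-oxopropan-2-yl]-5-{[(4-methoxybenzyl)oxy]methyl}-2,2-dimethyl-1,3-dioxolane-4-carboxylate | C/C=C/COC(=O)[C@@]1([C@@H](C)C(=O)OCC)OC(C)(C)O[C@H]1COCc1ccc(OC)cc1
F4 | step 4 | (2E)-but-2-en-1-yl (4S,5S)-5-{[(4-methoxybenzyl)oxy]methyl}-2,2-dimethyl-4-[(2R)-1-oxopropan-2-yl]-1,3-dioxolane-4-carboxylate | C/C=C/COC(=O)[C@@]1([C@@H](C)C=O)OC(C)(C)O[C@H]1COCc1ccc(OC)cc1
F5 | step 4 | (2E)-but-2-en-1-yl (4S,5S)-4-[(2S)-but-3-en-2-yl]-5-{[(4-methoxybenzyl)oxy]methyl}-2,2-dimethyl-1,3-dioxolane-4-carboxylate | C/C=C/COC(=O)[C@@]1([C@@H](C)C=C)OC(C)(C)O[C@H]1COCc1ccc(OC)cc1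
F6 | step 13 | (3aR,5S,6S,7S,8S,8aR)-7-[(2E)-but-2-enoyl]-5-hydroxy-7,8-(isopropylidenedioxy)-6-methyl-3-methylideneoctahydro-2H-cyclohepta[b]furan-2-one | C=C1C(=O)O[C@@H]2[C@@H]1C[C@H](O)[C@H](C)[C@@](OC3(C)C)(C(=O)/C=C/C)[C@H]2O3
F7 | step 13 | (3aR,6R,7S,8S,8aR)-7-[(2E)-but-2-enoyl]-7,8-(isopropylidenedioxy)-6-methyl-3-methylidenehexahydro-2H-cyclohepta[b]furan-2,5(3H)-dione | C=C1C(=O)O[C@@H]2[C@@H]1CC(=O)[C@H](C)[C@@](OC3(C)C)(C(=O)/C=C/C)[C@H]2O3
F8 | step 13 | (3aR,6R,7S,8S,8aR)-7-[(2E)-but-2-enoyl]-7,8-dihydroxy-6-methyl-3-methylidenehexahydro-2H-cyclohepta[b]furan-2,5(3H)-dione | C=C1C(=O)O[C@@H]2[C@@H]1CC(=O)[C@H](C)[C@@](O)(C(=O)/C=C/C)[C@H]2O
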